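Locants: the first dihydrobenzofuran is O1, C2, C3, C3a, C4–C7, C7a (benzo ring = ring A). The second carries primed locants (benzo ring = ring B). The two are joined by the C3–C5' bond.

## The problem

The target 30 is a resveratrol-type trimer in which two trans-2,3-diaryl-2,3-dihydrobenzofurans are joined by one C–C bond from C3 of the first to C5' of ring B of the second. Ring A also carries an (E)-4-hydroxystyryl group at C4, directly beside the junction, and the molecule has seven free phenols. There are four stereocentres in two adjacent trans pairs, (2S,3S) and (2'R,3'R). Within a pair the all-carbon centre (C3, C3') cannot epimerise, whereas its oxygen-bearing neighbour (C2, C2') is a 4-oxybenzylic aryl ether that can ionise and re-close. C3 can therefore correct C2, and C3' can correct C2', towards trans, but not the reverse. The two pairs are separated by ring B and cannot relay to each other, so the sense of the second pair has to be imposed by a reagent while the first is already present. The (E)-stilbene is prone to acid-induced cyclisation onto neighbouring arenes, to photoisomerisation and to hydrogenation. The polyphenol is easily oxidised, and both benzylic C–O bonds are labile to acid and hydrogenolysis, so deprotection must come last. What makes a one-step construction thinkable is that C2 and C3 are adjacent sp3 carbons, C2 carrying oxygen and an aryl group, C3 carrying ring A and ring B. This is the pattern left by anti addition of an aryl group (at C2) and an aryl–palladium unit (at C3) across an (E)-alkenylboron compound on ring A, with boron marking the place of the C2 oxygen.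

## Retrosynthesis

**30 to 29.** The seven O–CH3 bonds are cut last, giving heptamethyl ether 29. Methyl is the one phenol protecting group that survives aryllithium, palladium, alkaline peroxide and fluoride alike. The forward step must cleave seven ethers without letting the stilbene or the two benzylic C–O bonds react irreversibly.

**29 to 27 and 28.** The C4–vinyl bond is cut, giving aryl chloride 27 and 4-methoxystyrene 28. Olefination of a C4 aldehyde would instead place a carbonyl (or acetal) next to the reacting alkene in the key step, where an aryllithium is used. A chloride is inert there and small. 27 lacks the stilbene, so all earlier steps are free of concern for it. The forward Heck reaction must enter a hindered C–Cl bond and give the E alkene.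

**27 to 26 and 25.** The first dihydrofuran is opened at O1–C2, giving phenol alcohol 26 and, with the phenol masked as a SEM ether, alcohol 25. Cutting O1–C7a instead (aryl C–O coupling) would close with retention at C2 and require a syn adduct, which the anti addition planned below cannot supply. An SN2 closure with inversion fits it exactly. The precursor is acyclic with both stereocentres in place. The forward closure must invert C2, and C3 backs it up because trans is also the thermodynamic result. SEM is chosen because it is removed by fluoride, not by acid or hydrogen, in the presence of an ionisable benzylic alcohol, an aryl chloride and a benzylic ring ether.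

**25 to 24.** The C2–O bond is traced to a C2–B bond in boronate 24. Oxidation of C–B is stereoretentive, and boron is what permits the next cut.

**24 to 9, 22 (from 21) and 20.** Two bonds are cut together, C2–aryl and C3–C5'. This divides the molecule into three pieces of similar size: alkenylboronate 9 (ring A), 4-methoxyphenyllithium 22 from 4-bromoanisole 21, and aryl bromide 20 (the complete second dihydrobenzofuran). It creates C2 and C3 in one step from an achiral alkene.

- The neighbouring cuts are weaker. A C2–C3 cut (aldol or benzoin type) passes through a ketone with an epimerisable triaryl α-centre. Arylation at C3–C3a would have to tell two similar aryl groups apart.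
- The forward reaction is a three-component conjunctive cross-coupling. The aryl group migrates from boron to C2 while palladium, carrying ring B, bonds to C3 on the opposite face.
- It must prefer the metallate shift to plain Suzuki–Miyaura coupling of the alkenyl group. For that reason boron carries the hindered cis-1,2-dimethylacenaphthene-1,2-diol ("mac") ligand 7 in place of pinacol, which with β-substituted alkenes favours direct coupling.
- It must select one alkene face under control of the ligand on palladium, leave the ring A chloride alone and consume the ring B bromide.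

**9 to 5 and 7, and back to 1 and 6.** 9 is cut at B–O and C–B: hydroboration of alkyne 5 and exchange onto diol 7, which comes in one step from acenaphthoquinone 6. 5 comes from aldehyde 4 by one-carbon homologation, 4 from phenol 3, 3 from 2 by chelation-directed demethylation, and 2 by formylation of 1-chloro-3,5-dimethoxybenzene 1. The symmetrical arene 1 fixes chlorine, both oxygens and the side chain unambiguously. Direct ortho-formylation of a chloro methoxy phenol would have two competing ortho positions.

**20 to 19, 17/18, 16, 15, and back to 10, 11 and 13.** 20 is the C2' epimer of cis isomer 19, and 19 is cut at C2'–C3'. The forward reaction is intramolecular C–H insertion of the carbene from diazo compound 18 (made in the flask from hydrazone 17) into the benzylic C–H of a 4-methoxybenzyl ether. This forms the ring and both centres from an achiral precursor under catalyst control and tolerates the aryl bromide. The bromide cannot be introduced later, because the 3,5-dimethoxyphenyl ring would be halogenated first. 17 comes from ketone 16, 16 from carbinol 15, and 15 from aldehyde 12 and Grignard reagent 14 of 1-bromo-3,5-dimethoxybenzene 13. 12 comes from 5-bromo-2-hydroxy-3-methoxybenzaldehyde 10 and 4-methoxybenzyl chloride 11. Aldehyde 10 already has oxygen, methoxy and bromine where C7a', C7' and C5' need them.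

## Roads not taken

**Alternative 1:** The cut is C2'–C3' of the second dihydrofuran. Rh2(S-PTTL)4, dirhodium tetrakis[N-phthaloyl-(S)-tert-leucinate] (divalent rhodium), turns aryldiazoacetate A1 into a carbene that inserts into the benzylic C–H of its 4-methoxybenzyl ether. NaOMe in the work-up equilibrates the ester centre and gives trans ester A2.

- Merits: this insertion class is established for 2-aryl-3-carboxylate dihydrobenzofurans, the acetal at C5' is a ready aldehyde handle, and the trans relationship is reached by simple base equilibration.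
- Weak points: C3' of A2 carries an ester where the target needs a 3,5-dihydroxyphenyl group. Replacing it requires a decarboxylative arylation whose stereochemistry rests only on C2'. The plan also leaves the harder half untouched: the C3–C5' junction and the first ring would still have to be grown from the C5' aldehyde by a second asymmetric ring construction.
- Comparison: its key step is known chemistry, whereas step 13 of the chosen plan is not, and in that respect it is the safer road. The chosen plan in fact borrows the same logic for ring 2 (step 11), but with a diaryl carbene that places the aryl group on C3' directly. Against the known status of A2 it sets a convergent union of three fragments that creates the triaryl stereodiad and the inter-ring bond in a single operation.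

**Alternative 2:** The cut is three bonds of ring A (C3a–C7a, C4–C5, C6–C7). [Rh(cod)2]BF4 with BINAP (monovalent rhodium) cyclotrimerises ynol-ether diyne A3 with ethynylboronic acid pinacol ester A4 to give A5, closing ring A and the first dihydrofuran together.

- Merits: the substitution pattern of ring A is written by the alkynes, so no crowded tetrasubstituted arene has to be coupled at C3. That is exactly where the chosen plan is most strained. Boron at C6 becomes the phenol, the silyloxymethyl group becomes the stilbene, and no stereocentre is touched during ring formation.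
- Weak points: the C2/C3 stereodiad must already exist in A3, so the central problem is only moved. In A3, C3 is propargylic and doubly activated, and the ethynyl ether of a secondary benzylic alcohol can fragment thermally to a ketene and an alkene, erasing both centres. The orientation of A4 (boron at C6 or at C5) rests on a steric bias only. Three further functional-group changes follow.
- Comparison: it is better at the arene-forming event itself, which is insensitive to congestion. The chosen plan has to set against this that it makes the stereodiad and the junction at once, from an achiral alkene, instead of presupposing them.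

**Alternative 3:** The cut is O1'–C7a' (and C7'–O) of the second ring. LiTMP (lithium 2,2,6,6-tetramethylpiperidide) deprotonates the alcohol and the ring C–H between fluorine and the side chain of fluoroarene A6. Loss of LiF gives the aryne, the tethered alkoxide adds at C7a' and closes the dihydrofuran, and the C7' aryllithium is trapped with B(OMe)3 and oxidised with H2O2 to phenol A7.

- Merits: it needs no transition metal, it closes the ring with retention at C2' (no epimerisation step), and it installs the C7' oxygen in the same operation.
- Weak points: fluorine has a second ortho C–H (at C6', next to the acetal-bearing carbon), and lithiation there leads to an aryne the alkoxide cannot close onto. The doubly benzylic C3'–H next to an alkoxide is exposed to a lithium amide. The C7' anion must survive until borylation. A6 is a 1,2,2-triarylethanol with both stereocentres preset, which is the same kind of stereodiad the chosen key step is designed to make.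
- Comparison: for ring 2 alone it would be about as long as steps 7–12 and avoids the acid equilibration of step 12, which is a real advantage. It offers nothing for the first ring or the junction, and the chosen plan needs ring 2 only as a robust aryl bromide.

Key step: step 13

Assumption: the sense of induction of Rh2(R-PTAD)4 (step 11) and of the (Sp,Sp) ligand (step 13) is taken by analogy with simpler substrates; if either delivers the opposite face, its antipode is used and nothing else changes.

Step 1
Reactants: 1 1-chloro-3,5-dimethoxybenzene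
Product: 2 2-chloro-4,6-dimethoxybenzaldehyde
Conditions: POCl3, DMF, 0 → 80 °C; then H2O
Reagents that add atoms: N,N-dimethylformamide, CN(C)C=O; water, O
Why: Vilsmeier–Haack formylation: the chloroiminium ion attacks para to one methoxy group and ortho to the other (two equivalent positions), while the position between the two methoxy groups is the more hindered one.

Step 2
Reactants: 2 2-chloro-4,6-dimethoxybenzaldehyde
Product: 3 2-chloro-6-hydroxy-4-methoxybenzaldehyde
Conditions: BCl3, CH2Cl2, −78 → 0 °C; then H2O
Reagents that add atoms: none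
Why: Chelation-directed Lewis-acid ether cleavage: BCl3 bound to the aldehyde oxygen reaches only the ortho methoxy group, so the para methoxy group and the chloride remain.

Step 3
Reactants: 3 2-chloro-6-hydroxy-4-methoxybenzaldehyde
Product: 4 2-chloro-4-methoxy-6-{[2-(trimethylsilyl)ethoxy]methoxy}benzaldehyde
Conditions: SEMCl, i-Pr2NEt, CH2Cl2, 0 °C → rt
Reagents that add atoms: 2-(trimethylsilyl)ethoxymethyl chloride, C[Si](C)(C)CCOCCl
Why: O-alkylation of the phenol with an α-chloro ether (Williamson-type etherification); the SEM acetal is small, inert to aryllithium, palladium and alkaline peroxide, and is later removed by fluoride without acid.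

Step 4
Reactants: 4 2-chloro-4-methoxy-6-{[2-(trimethylsilyl)ethoxy]methoxy}benzaldehyde
Product: 5 1-chloro-2-ethynyl-5-methoxy-3-{[2-(trimethylsilyl)ethoxy]methoxy}benzene
Conditions: dimethyl (1-diazo-2-oxopropyl)phosphonate, K2CO3, MeOH, rt
Reagents that add atoms: dimethyl (1-diazo-2-oxopropyl)phosphonate, COP(=O)(OC)C(=[N+]=[N-])C(C)=O
Why: Seyferth–Gilbert homologation in its Ohira–Bestmann form: the diazophosphonate anion adds to the aldehyde, phosphate is eliminated and loss of N2 with a 1,2-hydrogen shift gives the terminal alkyne; SEM ether and aryl chloride are stable to carbonate in methanol.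

Step 5
Reactants: 6 acenaphthoquinone
Product: 7 (1R,2S)-1,2-dimethyl-1,2-dihydroacenaphthylene-1,2-diol (cis, meso; mac diol)
Conditions: AlMe3, toluene, 0 °C → rt; then H2O
Reagents that add atoms: trimethylaluminium, C[Al](C)C
Why: Double 1,2-addition of methyl to the 1,2-diketone; the second methyl group should enter anti to the bulky aluminium alkoxide and give mainly the cis diol, the only isomer able to bridge boron, and any trans diol is removed by crystallisation.

Step 6
Reactants: 5 1-chloro-2-ethynyl-5-methoxy-3-{[2-(trimethylsilyl)ethoxy]methoxy}benzene; 7 mac diol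
Product: 9 (E)-2-(2-chloro-4-methoxy-6-{[2-(trimethylsilyl)ethoxy]methoxy}phenyl)ethenylboronic acid mac ester (cyclic ester of diol 7), via catechol alkenylboronate 8 (not isolated)
Conditions: catecholborane, Cy2BH (10 mol%), THF, rt; then 7, rt
Reagents that add atoms: catecholborane, B1Oc2ccccc2O1
Why: Syn hydroboration of the terminal alkyne puts boron on the unhindered terminal carbon and gives the (E)-alkenyl catechol ester; the labile catechol is then displaced by the pre-organised cis diol (transesterification).

Step 7
Reactants: 10 5-bromo-2-hydroxy-3-methoxybenzaldehyde; 11 4-methoxybenzyl chloride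
Product: 12 5-bromo-3-methoxy-2-[(4-methoxybenzyl)oxy]benzaldehyde
Conditions: K2CO3, DMF, 60 °C
Reagents that add atoms: none
Why: Williamson etherification of the phenol; the 4-methoxybenzyl group supplies C2' with its aryl group and the benzylic C–H bond used in step 11.

Step 8
Reactants: 12 5-bromo-3-methoxy-2-[(4-methoxybenzyl)oxy]benzaldehyde; 13 1-bromo-3,5-dimethoxybenzene
Product: 15 rac-{5-bromo-3-methoxy-2-[(4-methoxybenzyl)oxy]phenyl}(3,5-dimethoxyphenyl)methanol, via 3,5-dimethoxyphenylmagnesium bromide 14 (not isolated)
Conditions: 13, Mg, THF, 40 °C; then 12, 0 °C → rt; H2O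
Reagents that add atoms: none
Why: Grignard addition to the aldehyde; at 0 °C the aryl bromide of 12 does not exchange with the arylmagnesium reagent, and the carbinol centre is removed in the next step.

Step 9
Reactants: 15 rac-{5-bromo-3-methoxy-2-[(4-methoxybenzyl)oxy]phenyl}(3,5-dimethoxyphenyl)methanol
Product: 16 {5-bromo-3-methoxy-2-[(4-methoxybenzyl)oxy]phenyl}(3,5-dimethoxyphenyl)methanone
Conditions: MnO2, CH2Cl2, rt
Reagents that add atoms: none
Why: Oxidation of a doubly benzylic alcohol to the diaryl ketone with activated MnO2, which leaves the 4-methoxybenzyl ether and the aryl bromide intact.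

Step 10
Reactants: 16 {5-bromo-3-methoxy-2-[(4-methoxybenzyl)oxy]phenyl}(3,5-dimethoxyphenyl)methanone
Product: 17 hydrazone of ketone 16 (mixture of E and Z isomers)
Conditions: N2H4·H2O, AcOH (cat.), EtOH, reflux
Reagents that add atoms: hydrazine, NN
Why: Acid-catalysed condensation of the ketone with hydrazine (addition–elimination); both C=N isomers serve, since the geometry is lost on oxidation.

Step 11
Reactants: 17 hydrazone of ketone 16
Product: 19 (2S,3R)-5-bromo-3-(3,5-dimethoxyphenyl)-7-methoxy-2-(4-methoxyphenyl)-2,3-dihydro-1-benzofuran (cis), via diaryldiazomethane 18 (not isolated)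
Conditions: MnO2, CH2Cl2, 0 °C; filter; Rh2(R-PTAD)4 (1 mol%), 0 °C
Reagents that add atoms: none
Why: MnO2 dehydrogenates the hydrazone to the diazo compound, and the chiral dirhodium tetracarboxylate (divalent rhodium) converts it into a donor/donor carbene that inserts into the benzylic C–H of the 4-methoxybenzyl ether (intramolecular 1,5 C–H insertion), a known enantioselective entry to cis-2,3-diaryl-2,3-dihydrobenzofurans. Both centres are set by the catalyst in the concerted insertion; C3' is the one that counts, since C2' is corrected in step 12.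

Step 12
Reactants: 19 (2S,3R)-5-bromo-3-(3,5-dimethoxyphenyl)-7-methoxy-2-(4-methoxyphenyl)-2,3-dihydro-1-benzofuran
Product: 20 (2R,3R)-5-bromo-3-(3,5-dimethoxyphenyl)-7-methoxy-2-(4-methoxyphenyl)-2,3-dihydro-1-benzofuran (trans)
Conditions: CF3CO2H, CH2Cl2 (dilute), 0 °C → rt
Reagents that add atoms: none
Why: Acid-mediated equilibration: protonation at O1' and ionisation of the C2'–O bond give a tethered 4-methoxybenzylic cation that re-closes to the thermodynamically preferred trans ring, the non-epimerisable C3' dictating C2'. This is the ionisation by which 4-methoxybenzyl aryl ethers are cleaved by CF3CO2H, reversible here because the phenol stays attached.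

Step 13
Reactants: 9 (E)-alkenylboronic acid mac ester; 21 4-bromoanisole; 20 (2R,3R)-5-bromo-3-(3,5-dimethoxyphenyl)-7-methoxy-2-(4-methoxyphenyl)-2,3-dihydro-1-benzofuran
Product: 24 mac ester of (1R,2S)-2-(2-chloro-4-methoxy-6-{[2-(trimethylsilyl)ethoxy]methoxy}phenyl)-2-[(2R,3R)-3-(3,5-dimethoxyphenyl)-7-methoxy-2-(4-methoxyphenyl)-2,3-dihydro-1-benzofuran-5-yl]-1-(4-methoxyphenyl)ethylboronic acid, via 4-methoxyphenyllithium 22 (not isolated), via lithium alkenyl(aryl)boron ate complex 23 (not isolated)
Conditions: 21, t-BuLi (2 equiv), Et2O, −78 °C; 9, THF, −78 °C → rt; then Pd(OAc)2 (3 mol%), (Sp,Sp)-MandyPhos [1,1'-bis(diphenylphosphino)-2,2'-bis(α-(dimethylamino)benzyl)ferrocene], NaOTf, 20, THF, 60 °C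
Reagents that add atoms: none
Why: Proposed new method: 4-methoxyphenyllithium 22 adds to boron of 9 to give ate complex 23; oxidative addition of bromide 20 to zerovalent palladium, with bromide removed as NaBr, gives a cationic aryl–palladium species (divalent palladium) that binds the alkene of 23 and induces a 1,2-shift of the 4-methoxyphenyl group from boron to the α-carbon (C2) anti to the forming Pd–C3 bond, and reductive elimination then joins C3 to C5' with retention. The closest known reaction type is the palladium/MandyPhos enantioselective conjunctive cross-coupling of alkenylboron ate complexes with aryl electrophiles, established for β-alkyl alkenyl mac esters but not for a β-aryl alkene with two ortho substituents. No ring is closed. The two new stereocentres form together: their relative configuration follows from stereospecific anti addition across the E alkene, and their absolute sense from the alkene face on which the chiral bisphosphine lets palladium bind, so the distant centres of 20 should have no say. The step needs the metallate shift to beat direct transmetallation of the alkenyl group (Suzuki–Miyaura product), and the hindered oxygen atoms of the mac ligand are there to deny palladium the Pd–O–B contact that transmetallation requires. It needs reductive elimination to outrun β-hydride elimination at a crowded benzylic palladium centre, which the wide-bite-angle ferrocenyl bisphosphine should favour, and ring A can rotate so that its small chlorine, not the SEM ether, faces the metal. It needs the C–Cl bond of ring A to stay intact, which it should with a catalyst that enters C–Br at 60 °C.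

Step 14
Reactants: 24 mac boronate from step 13
Product: 25 (1R,2S)-2-(2-chloro-4-methoxy-6-{[2-(trimethylsilyl)ethoxy]methoxy}phenyl)-2-[(2R,3R)-3-(3,5-dimethoxyphenyl)-7-methoxy-2-(4-methoxyphenyl)-2,3-dihydro-1-benzofuran-5-yl]-1-(4-methoxyphenyl)ethan-1-ol
Conditions: H2O2, NaOH, THF/H2O, 0 °C → rt
Reagents that add atoms: hydrogen peroxide, OO
Why: Oxidation of the C–B bond by alkaline hydrogen peroxide (1,2-shift of carbon from boron to oxygen) proceeds with retention, so C2 keeps the configuration set in step 13; SEM ether, aryl chloride and methyl ethers are inert.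

Step 15
Reactants: 25 SEM-protected alcohol
Product: 26 3-chloro-2-{(1S,2R)-1-[(2R,3R)-3-(3,5-dimethoxyphenyl)-7-methoxy-2-(4-methoxyphenyl)-2,3-dihydro-1-benzofuran-5-yl]-2-hydroxy-2-(4-methoxyphenyl)ethyl}-5-methoxyphenol
Conditions: TBAF, THF, 65 °C
Reagents that add atoms: none
Why: Fluoride attack at silicon fragments the SEM group (β-elimination of ethene, then loss of formaldehyde) and frees the phenol without acid, so the ionisable 4-methoxybenzylic alcohol is not disturbed.

Step 16
Reactants: 26 phenol alcohol
Product: 27 (2S,3S)-4-chloro-3-[(2R,3R)-3-(3,5-dimethoxyphenyl)-7-methoxy-2-(4-methoxyphenyl)-2,3-dihydro-1-benzofuran-5-yl]-6-methoxy-2-(4-methoxyphenyl)-2,3-dihydro-1-benzofuran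
Conditions: PPh3, DIAD, THF, 0 °C → rt
Reagents that add atoms: none
Why: Intramolecular Mitsunobu etherification: the secondary alcohol is activated as its oxyphosphonium salt and displaced by the ortho phenoxide in a 5-exo-tet SN2 closure with inversion at C2, which turns the (1S,2R) side chain into the trans (2S,3S) ring. Should the displacement take on SN1 character, closure still favours the trans isomer.

Step 17
Reactants: 27 aryl chloride; 28 4-methoxystyrene
Product: 29 (2S,3S)-3-[(2R,3R)-3-(3,5-dimethoxyphenyl)-7-methoxy-2-(4-methoxyphenyl)-2,3-dihydro-1-benzofuran-5-yl]-6-methoxy-2-(4-methoxyphenyl)-4-[(E)-2-(4-methoxyphenyl)ethenyl]-2,3-dihydro-1-benzofuran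
Conditions: Pd2(dba)3, P(t-Bu)3, Cy2NMe, dioxane, 100 °C
Reagents that add atoms: none
Why: Heck reaction of an aryl chloride under the Pd/P(t-Bu)3/Cy2NMe conditions used for unactivated and ortho-substituted aryl chlorides; insertion places the aryl group on the terminal alkene carbon and syn β-hydride elimination gives the (E)-stilbene.

Step 18
Reactants: 29 heptamethyl ether
Product: 30 (2S,3S)-3-[(2R,3R)-3-(3,5-dihydroxyphenyl)-7-hydroxy-2-(4-hydroxyphenyl)-2,3-dihydro-1-benzofuran-5-yl]-2-(4-hydroxyphenyl)-4-[(E)-2-(4-hydroxyphenyl)ethenyl]-2,3-dihydro-1-benzofuran-6-ol (target)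
Conditions: BBr3, CH2Cl2, −78 °C → rt; then H2O
Reagents that add atoms: none
Why: Lewis-acid cleavage of all seven aryl methyl ethers by BBr3 (bromide attacks the O-methyl group of the boron-bound ether), the usual last step for stilbenoid oligomers. C3 and C3' cannot epimerise, and any transient opening at C2 or C2' re-closes to the trans rings already present.

## Compound list

1 | 1-chloro-3,5-dimethoxybenzene | COc1cc(Cl)cc(OC)c1 | starting material
2 | 2-chloro-4,6-dimethoxybenzaldehyde | COc1cc(Cl)c(C=O)c(OC)c1 | intermediate
3 | 2-chloro-6-hydroxy-4-methoxybenzaldehyde | COc1cc(O)c(C=O)c(Cl)c1 | intermediate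
4 | 2-chloro-4-methoxy-6-{[2-(trimethylsilyl)ethoxy]methoxy}benzaldehyde | COc1cc(Cl)c(C=O)c(OCOCC[Si](C)(C)C)c1 | intermediate
5 | 1-chloro-2-ethynyl-5-methoxy-3-{[2-(trimethylsilyl)ethoxy]methoxy}benzene | COc1cc(Cl)c(C#C)c(OCOCC[Si](C)(C)C)c1 | intermediate
6 | acenaphthoquinone (acenaphthylene-1,2-dione) | O=C1C(=O)c2cccc3cccc1c23 | starting material
7 | (1R,2S)-1,2-dimethyl-1,2-dihydroacenaphthylene-1,2-diol (cis, meso; mac diol) | C[C@@]1(O)c2cccc3cccc(c23)[C@]1(C)O | intermediate
8 | 2-[(E)-2-(2-chloro-4-methoxy-6-{[2-(trimethylsilyl)ethoxy]methoxy}phenyl)ethenyl]-1,3,2-benzodioxaborole | C[Si](C)(C)CCOCOc1cc(OC)cc(Cl)c1/C=C/B1Oc2ccccc2O1 | intermediate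
9 | (E)-2-(2-chloro-4-methoxy-6-{[2-(trimethylsilyl)ethoxy]methoxy}phenyl)ethenylboronic acid, cyclic ester with diol 7 (mac ester) | C[Si](C)(C)CCOCOc1cc(OC)cc(Cl)c1/C=C/B1O[C@]2(C)c3cccc4cccc(c34)[C@]2(C)O1 | intermediate
10 | 5-bromo-2-hydroxy-3-methoxybenzaldehyde | O=Cc1cc(Br)cc(OC)c1O | starting material
11 | 4-methoxybenzyl chloride | COc1ccc(CCl)cc1 | starting material
12 | 5-bromo-3-methoxy-2-[(4-methoxybenzyl)oxy]benzaldehyde | O=Cc1cc(Br)cc(OC)c1OCc1ccc(OC)cc1 | intermediate
13 | 1-bromo-3,5-dimethoxybenzene | COc1cc(Br)cc(OC)c1 | starting material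
14 | 3,5-dimethoxyphenylmagnesium bromide | COc1cc([Mg]Br)cc(OC)c1 | intermediate
15 | rac-{5-bromo-3-methoxy-2-[(4-methoxybenzyl)oxy]phenyl}(3,5-dimethoxyphenyl)methanol | OC(c1cc(OC)cc(OC)c1)c1cc(Br)cc(OC)c1OCc1ccc(OC)cc1 | intermediate
16 | {5-bromo-3-methoxy-2-[(4-methoxybenzyl)oxy]phenyl}(3,5-dimethoxyphenyl)methanone | O=C(c1cc(OC)cc(OC)c1)c1cc(Br)cc(OC)c1OCc1ccc(OC)cc1 | intermediate
17 | hydrazone of ketone 16 (E/Z mixture) | NN=C(c1cc(OC)cc(OC)c1)c1cc(Br)cc(OC)c1OCc1ccc(OC)cc1 | intermediate
18 | 5-bromo-1-[diazo(3,5-dimethoxyphenyl)methyl]-3-methoxy-2-[(4-methoxybenzyl)oxy]benzene | [N-]=[N+]=C(c1cc(OC)cc(OC)c1)c1cc(Br)cc(OC)c1OCc1ccc(OC)cc1 | intermediate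
19 | (2S,3R)-5-bromo-3-(3,5-dimethoxyphenyl)-7-methoxy-2-(4-methoxyphenyl)-2,3-dihydro-1-benzofuran (cis) | Brc1cc(OC)c2c(c1)[C@@H](c1cc(OC)cc(OC)c1)[C@@H](c1ccc(OC)cc1)O2 | intermediate
20 | (2R,3R)-5-bromo-3-(3,5-dimethoxyphenyl)-7-methoxy-2-(4-methoxyphenyl)-2,3-dihydro-1-benzofuran (trans) | Brc1cc(OC)c2c(c1)[C@@H](c1cc(OC)cc(OC)c1)[C@H](c1ccc(OC)cc1)O2 | intermediate
21 | 4-bromoanisole | COc1ccc(Br)cc1 | starting material
22 | 4-methoxyphenyllithium | [Li]c1ccc(OC)cc1 | intermediate
23 | lithium ate complex of 9 with a 4-methoxyphenyl group on boron (either configuration at boron) | [Li+].C[Si](C)(C)CCOCOc1cc(OC)cc(Cl)c1/C=C/[B-]1(c2ccc(OC)cc2)O[C@]2(C)c3cccc4cccc(c34)[C@]2(C)O1 | intermediate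
24 | mac ester of (1R,2S)-2-(2-chloro-4-methoxy-6-{[2-(trimethylsilyl)ethoxy]methoxy}phenyl)-2-[(2R,3R)-3-(3,5-dimethoxyphenyl)-7-methoxy-2-(4-methoxyphenyl)-2,3-dihydro-1-benzofuran-5-yl]-1-(4-methoxyphenyl)ethylboronic acid | C[Si](C)(C)CCOCOc1cc(OC)cc(Cl)c1[C@H](c1cc(OC)c2c(c1)[C@@H](c1cc(OC)cc(OC)c1)[C@H](c1ccc(OC)cc1)O2)[C@H](c1ccc(OC)cc1)B1O[C@]2(C)c3cccc4cccc(c34)[C@]2(C)O1 | intermediate
25 | (1R,2S)-2-(2-chloro-4-methoxy-6-{[2-(trimethylsilyl)ethoxy]methoxy}phenyl)-2-[(2R,3R)-3-(3,5-dimethoxyphenyl)-7-methoxy-2-(4-methoxyphenyl)-2,3-dihydro-1-benzofuran-5-yl]-1-(4-methoxyphenyl)ethan-1-ol | C[Si](C)(C)CCOCOc1cc(OC)cc(Cl)c1[C@H](c1cc(OC)c2c(c1)[C@@H](c1cc(OC)cc(OC)c1)[C@H](c1ccc(OC)cc1)O2)[C@H](c1ccc(OC)cc1)O | intermediate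
26 | 3-chloro-2-{(1S,2R)-1-[(2R,3R)-3-(3,5-dimethoxyphenyl)-7-methoxy-2-(4-methoxyphenyl)-2,3-dihydro-1-benzofuran-5-yl]-2-hydroxy-2-(4-methoxyphenyl)ethyl}-5-methoxyphenol | Oc1cc(OC)cc(Cl)c1[C@H](c1cc(OC)c2c(c1)[C@@H](c1cc(OC)cc(OC)c1)[C@H](c1ccc(OC)cc1)O2)[C@H](c1ccc(OC)cc1)O | intermediate
27 | (2S,3S)-4-chloro-3-[(2R,3R)-3-(3,5-dimethoxyphenyl)-7-methoxy-2-(4-methoxyphenyl)-2,3-dihydro-1-benzofuran-5-yl]-6-methoxy-2-(4-methoxyphenyl)-2,3-dihydro-1-benzofuran | Clc1cc(OC)cc2c1[C@H](c1cc(OC)c3c(c1)[C@@H](c1cc(OC)cc(OC)c1)[C@H](c1ccc(OC)cc1)O3)[C@@H](c1ccc(OC)cc1)O2 | intermediate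
28 | 4-methoxystyrene | C=Cc1ccc(OC)cc1 | starting material
29 | (2S,3S)-3-[(2R,3R)-3-(3,5-dimethoxyphenyl)-7-methoxy-2-(4-methoxyphenyl)-2,3-dihydro-1-benzofuran-5-yl]-6-methoxy-2-(4-methoxyphenyl)-4-[(E)-2-(4-methoxyphenyl)ethenyl]-2,3-dihydro-1-benzofuran | COc1ccc(/C=C/c2cc(OC)cc3c2[C@H](c2cc(OC)c4c(c2)[C@@H](c2cc(OC)cc(OC)c2)[C@H](c2ccc(OC)cc2)O4)[C@@H](c2ccc(OC)cc2)O3)cc1 | intermediate
30 | (2S,3S)-3-[(2R,3R)-3-(3,5-dihydroxyphenyl)-7-hydroxy-2-(4-hydroxyphenyl)-2,3-dihydro-1-benzofuran-5-yl]-2-(4-hydroxyphenyl)-4-[(E)-2-(4-hydroxyphenyl)ethenyl]-2,3-dihydro-1-benzofuran-6-ol (CNP0172909.1) | Oc1ccc(/C=C/c2cc(O)cc3c2[C@H](c2cc(O)c4c(c2)[C@@H](c2cc(O)cc(O)c2)[C@H](c2ccc(O)cc2)O4)[C@@H](c2ccc(O)cc2)O3)cc1 | target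

## Step count and least certain steps

Total: 18 steps. Longest linear sequence: 12 steps (steps 7–12, 13, 14–18). The ring A branch (steps 1–4 and 6) and the diol (step 5) converge at step 13.

**Step 13 (key step, Proposed new method).**
- Most likely failures: direct transmetallation of the alkenyl group to palladium overtaking the metallate shift; failure of the alkene to bind because the β-aryl group carries two ortho substituents; β-hydride elimination from the crowded benzylic alkylpalladium; insufficient facial discrimination.
- Fallback (known chemistry only; sets out from 3 and 20, returns at 27): the first ring is made the way the second one was. Phenol 3 is alkylated with 11 (K2CO3, DMF) to 2-chloro-4-methoxy-6-[(4-methoxybenzyl)oxy]benzaldehyde F1. Bromide 20 is lithiated (n-BuLi, THF, −78 °C) to the 5-lithio derivative F2, which adds to F1 to give diaryl carbinol F3 as a mixture at the carbinol centre. MnO2 gives ketone F4, hydrazine in refluxing n-butanol its hydrazone F5, and MnO2 the diazo compound F6. Rh2(S-PTAD)4 (the antipode of the step 11 catalyst, since C3 has the opposite sense to C3') should convert F6 by benzylic C–H insertion into the cis (2R,3S) 4-chloro dihydrobenzofuran F7. CF3CO2H as in step 12 then inverts C2 and gives 27.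
- Cost of the fallback: six operations replace four, and a hydrazone must be formed at a diaryl ketone in which one ring has both ortho positions occupied.

**Step 12.**
- Most likely failures: incomplete equilibration, or intermolecular Friedel–Crafts capture of the benzylic cation by a 3,5-dimethoxyphenyl ring of a second molecule.
- Fallback (sets out from 19, returns at 20): BBr3 (CH2Cl2, −78 → 0 °C) removes the four methyl groups and gives the cis tetraphenol F8. With the 4-hydroxyphenyl group free, K2CO3 in acetone opens the ring reversibly to a neutral para-quinone methide (retro-oxa-Michael addition) and returns the trans tetraphenol F9. MeI added to the same base re-methylates it to 20.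

**Step 16.**
- Most likely failures: elimination of the activated alcohol towards the triarylethylene (the C3–H is doubly benzylic), or sluggish activation of a carbinol next to a triaryl carbon.
- Fallback (sets out from 26, returns at 27, makes no new compound, F0): closure by ionisation instead of displacement, with catalytic camphorsulfonic acid in CH2Cl2 at −20 °C. The 4-methoxybenzylic cation is trapped by the neighbouring phenol, and trans closure is preferred kinetically and thermodynamically under control of C3. The risk accepted is a competing hydride shift from C3, so the acid is kept catalytic and cold.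

**Step 17.**
- Most likely failures: slow alkene insertion at the hindered aryl–palladium intermediate, leading to reduction of the C–Cl bond, or loss of regiocontrol with the electron-rich styrene.
- Fallback (sets out from 27, returns at 29, makes no new compound, F0): Suzuki–Miyaura coupling with commercial (E)-2-(4-methoxyphenyl)ethenylboronic acid pinacol ester (Pd(OAc)2, SPhos, K3PO4, toluene/H2O, 90 °C). This replaces carbopalladation by transmetallation and brings the E alkene ready-made.

**Step 18.**
- Most likely failures: acid-promoted attack of a neighbouring arene on the protonated stilbene, or oligomerisation during the time seven ether cleavages require.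
- Fallback (sets out from 29, returns at 30, makes no new compound, F0): nucleophilic demethylation with sodium dodecanethiolate (C12H25SNa) in N-methylpyrrolidone at 130 °C. No cation is formed under these basic conditions, and any reversible opening of the rings through para-quinone methides returns the trans isomers.

## Further compounds

F1 | step 13 | 2-chloro-4-methoxy-6-[(4-methoxybenzyl)oxy]benzaldehyde | O=Cc1c(Cl)cc(OC)cc1OCc1ccc(OC)cc1
F2 | step 13 | [(2R,3R)-3-(3,5-dimethoxyphenyl)-7-methoxy-2-(4-methoxyphenyl)-2,3-dihydro-1-benzofuran-5-yl]lithium | [Li]c1cc(OC)c2c(c1)[C@@H](c1cc(OC)cc(OC)c1)[C@H](c1ccc(OC)cc1)O2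
F3 | step 13 | {2-chloro-4-methoxy-6-[(4-methoxybenzyl)oxy]phenyl}[(2R,3R)-3-(3,5-dimethoxyphenyl)-7-methoxy-2-(4-methoxyphenyl)-2,3-dihydro-1-benzofuran-5-yl]methanol (both carbinol epimers) | OC(c1c(Cl)cc(OC)cc1OCc1ccc(OC)cc1)c1cc(OC)c2c(c1)[C@@H](c1cc(OC)cc(OC)c1)[C@H](c1ccc(OC)cc1)O2
F4 | step 13 | {2-chloro-4-methoxy-6-[(4-methoxybenzyl)oxy]phenyl}[(2R,3R)-3-(3,5-dimethoxyphenyl)-7-methoxy-2-(4-methoxyphenyl)-2,3-dihydro-1-benzofuran-5-yl]methanone | O=C(c1c(Cl)cc(OC)cc1OCc1ccc(OC)cc1)c1cc(OC)c2c(c1)[C@@H](c1cc(OC)cc(OC)c1)[C@H](c1ccc(OC)cc1)O2
F5 | step 13 | hydrazone of ketone F4 (E/Z mixture) | NN=C(c1c(Cl)cc(OC)cc1OCc1ccc(OC)cc1)c1cc(OC)c2c(c1)[C@@H](c1cc(OC)cc(OC)c1)[C@H](c1ccc(OC)cc1)O2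
F6 | step 13 | diazo compound from hydrazone F5 | [N-]=[N+]=C(c1c(Cl)cc(OC)cc1OCc1ccc(OC)cc1)c1cc(OC)c2c(c1)[C@@H](c1cc(OC)cc(OC)c1)[C@H](c1ccc(OC)cc1)O2
F7 | step 13 | (2R,3S)-4-chloro-3-[(2R,3R)-3-(3,5-dimethoxyphenyl)-7-methoxy-2-(4-methoxyphenyl)-2,3-dihydro-1-benzofuran-5-yl]-6-methoxy-2-(4-methoxyphenyl)-2,3-dihydro-1-benzofuran (cis first ring) | Clc1cc(OC)cc2c1[C@H](c1cc(OC)c3c(c1)[C@@H](c1cc(OC)cc(OC)c1)[C@H](c1ccc(OC)cc1)O3)[C@H](c1ccc(OC)cc1)O2
F8 | step 12 | (2S,3R)-5-bromo-3-(3,5-dihydroxyphenyl)-2-(4-hydroxyphenyl)-2,3-dihydro-1-benzofuran-7-ol (cis) | Brc1cc(O)c2c(c1)[C@@H](c1cc(O)cc(O)c1)[C@@H](c1ccc(O)cc1)O2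
F9 | step 12 | (2R,3R)-5-bromo-3-(3,5-dihydroxyphenyl)-2-(4-hydroxyphenyl)-2,3-dihydro-1-benzofuran-7-ol (trans) | Brc1cc(O)c2c(c1)[C@@H](c1cc(O)cc(O)c1)[C@H](c1ccc(O)cc1)O2
F0 | step 16 | none | none
F0 | step 17 | none | none
F0 | step 18 | none | none
A1 | alternative 1 | methyl 2-diazo-2-{5-(1,3-dioxolan-2-yl)-3-methoxy-2-[(4-methoxybenzyl)oxy]phenyl}acetate | COC(=O)C(=[N+]=[N-])c1cc(C2OCCO2)cc(OC)c1OCc1ccc(OC)cc1
A2 | alternative 1 | methyl (2R,3R)-5-(1,3-dioxolan-2-yl)-7-methoxy-2-(4-methoxyphenyl)-2,3-dihydro-1-benzofuran-3-carboxylate (trans) | C1COC(O1)c1cc(OC)c2c(c1)[C@@H](C(=O)OC)[C@H](c1ccc(OC)cc1)O2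
A3 | alternative 2 | ethynyl ether of the acyclic stereodiad: 5-(tert-butyldimethylsilyloxy)-1-(4-methoxyphenyl)-2-[second dihydrobenzofuran-5-yl]pent-3-yn-1-yl ethynyl ether, C2 and C3 as in the target | CC(C)(C)[Si](C)(C)OCC#C[C@H](c1cc(OC)c2c(c1)[C@@H](c1cc(OC)cc(OC)c1)[C@H](c1ccc(OC)cc1)O2)[C@@H](c1ccc(OC)cc1)OC#C
A4 | alternative 2 | ethynylboronic acid pinacol ester | C#CB1OC(C)(C)C(C)(C)O1
A5 | alternative 2 | 6-boryl-4-(silyloxymethyl) first dihydrobenzofuran bearing the second one at C3 | CC(C)(C)[Si](C)(C)OCc1cc(B2OC(C)(C)C(C)(C)O2)cc2c1[C@H](c5cc(OC)c6c(c5)[C@@H](c5cc(OC)cc(OC)c5)[C@H](c5ccc(OC)cc5)O6)[C@@H](c1ccc(OC)cc1)O2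
A6 | alternative 3 | (1R,2R)-2-[3-(dimethoxymethyl)-5-fluorophenyl]-2-(3,5-dimethoxyphenyl)-1-(4-methoxyphenyl)ethan-1-ol | COC(OC)c1cc(F)cc(c1)[C@@H](c1cc(OC)cc(OC)c1)[C@H](c1ccc(OC)cc1)O
A7 | alternative 3 | (2R,3R)-5-(dimethoxymethyl)-3-(3,5-dimethoxyphenyl)-2-(4-methoxyphenyl)-2,3-dihydro-1-benzofuran-7-ol | COC(OC)c1cc(O)c2c(c1)[C@@H](c1cc(OC)cc(OC)c1)[C@H](c1ccc(OC)cc1)O2
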